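The target is cut at C9–C10 into a ring-free C1–C9 chain and a bis-furan electrophile, and the chain rests on a Wittig–Still [2,3] rearrangement. The feature exploited is the Z-trisubstituted C6=C7 alkene, in which the C7 methyl is trans and the C8 chain is cis to C5; neither furan (ring A, ring B) takes part. In one operation the shift forms C8–C9, moves the alkene from C7=C8 to C6=C7 with Z geometry and releases the C9 alcohol. Its precursor is the stannylmethyl ether of a C6 isopropenyl carbinol (either epimer), made from (R)-citronellol, which supplies C1–C6 and the C3 centre; C1 travels as a silyl ether.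

Key step: step 5

Remark: atoms are numbered along the chain from the ester carbonyl carbon C1 through the stereocentre C3 and the alkene C6=C7 to the methylene C10 on ring A (the 2,4-disubstituted furan); ring B is the furan-3-yl ring. The target is the (3R,6Z) isomer, and C3 of (R)-citronellol has the same spatial arrangement. Compounds 5, 8, 15 and 16 are assumed to be purchased.

Step 1
Reactants: 1 (R)-citronellol
Product: 2 tert-butyl{[(3R)-3,7-dimethyloct-6-en-1-yl]oxy}dimethylsilane
Conditions: TBSCl, imidazole, CH2Cl2, 0 °C → rt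
Reagents that add atoms: tert-butyldimethylsilyl chloride, CC(C)(C)[Si](C)(C)Cl
Why: Standard silyl ether protection: imidazole-promoted silylation of the unhindered primary alcohol should be clean and touches neither the alkene nor the C3 centre.

Step 2
Reactants: 2 tert-butyl{[(3R)-3,7-dimethyloct-6-en-1-yl]oxy}dimethylsilane
Product: 4 (4R)-6-[(tert-butyldimethylsilyl)oxy]-4-methylhexanal, via secondary ozonide 3 (not isolated)
Conditions: O3, CH2Cl2, −78 °C; then PPh3, −78 °C → rt
Reagents that add atoms: ozone, [O-][O+]=O
Why: Ozonolysis with reductive work-up should cleave the only alkene of 2 at C6=C7 to give the C6 aldehyde and acetone, while the silyl ether and the remote C3 centre are inert to ozone at −78 °C.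

Step 3
Reactants: 4 (4R)-6-[(tert-butyldimethylsilyl)oxy]-4-methylhexanal; 5 isopropenylmagnesium bromide
Product: 7 (6R)-8-[(tert-butyldimethylsilyl)oxy]-2,6-dimethyloct-1-en-3-ol (both C3 epimers), via bromomagnesium alkoxide 6 (not isolated)
Conditions: THF, −78 → 0 °C; then H2O
Reagents that add atoms: none
Why: Grignard 1,2-addition to the unhindered aldehyde brings in C7, its methyl group and C8; the new C6 carbinol centre forms without control, which is acceptable because step 5 destroys it.

Step 4
Reactants: 7 (6R)-8-[(tert-butyldimethylsilyl)oxy]-2,6-dimethyloct-1-en-3-ol; 8 (iodomethyl)tributylstannane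
Product: 10 tert-butyl(dimethyl)({(3R)-3,7-dimethyl-6-[(tributylstannyl)methoxy]oct-7-en-1-yl}oxy)silane (both C6 epimers), via potassium alkoxide 9 (not isolated)
Conditions: KH, THF, 0 °C; then 8, 0 °C → rt
Reagents that add atoms: none
Why: Williamson ether synthesis: the potassium alkoxide should displace iodide from the unhindered primary iodide 8 by SN2, and KH leaves the silyl ether and the alkene alone.

Step 5
Reactants: 10 tert-butyl(dimethyl)({(3R)-3,7-dimethyl-6-[(tributylstannyl)methoxy]oct-7-en-1-yl}oxy)silane
Product: 13 (3Z,7R)-9-{[tert-butyl(dimethyl)silyl]oxy}-3,7-dimethylnon-3-en-1-ol, via lithiomethyl ether 11 (not isolated), via lithium alkoxide 12 (not isolated)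
Conditions: n-BuLi, THF, −78 °C; then H2O
Reagents that add atoms: none
Why: n-BuLi swaps the tributylstannyl group for lithium at −78 °C (tetrabutylstannane is the by-product), and the resulting unstabilised α-alkoxy carbanion 11 should rearrange at once in a concerted, suprafacial [2,3] sigmatropic shift whose five-membered transition state is an envelope: C9 attacks the CH2 terminus C8 while the C6–O bond is given up and the π bond reappears between C6 and C7. This is the Wittig–Still rearrangement, well established for stannylmethyl ethers of 2-methylalk-1-en-3-ols, which are known to give Z-trisubstituted homoallylic alcohols. No ring is closed and no stereocentre is created; what the step has to deliver is the Z alkene. That selectivity should arise because the transition state is early and reactant-like, so the C5 chain on C6 prefers the pseudoaxial site where it escapes the gauche contact with the C7 methyl group, and this puts C5 and the new C8–C9 arm on the same side of C6=C7. The C6 configuration is erased in the process, so the epimer mixture 10 should funnel into one alkene, while C3 lies outside the reacting array and keeps its R configuration. A silyl ether is carried at C1 because it ignores n-BuLi, whereas the methyl ester of the target would be attacked.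

Step 6
Reactants: 13 (3Z,7R)-9-{[tert-butyl(dimethyl)silyl]oxy}-3,7-dimethylnon-3-en-1-ol
Product: 14 {[(3R,6Z)-9-bromo-3,7-dimethylnon-6-en-1-yl]oxy}(tert-butyl)dimethylsilane
Conditions: CBr4, PPh3, CH2Cl2, 0 °C
Reagents that add atoms: tetrabromomethane, BrC(Br)(Br)Br
Why: Appel reaction: the primary homoallylic alcohol should be converted into the bromide by SN2 on the alkoxyphosphonium ion under near-neutral conditions that leave the silyl ether and the Z alkene unchanged.

Step 7
Reactants: 15 3-bromofuran; 16 4-bromofuran-2-carbaldehyde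
Product: 19 (4-bromofuran-2-yl)(furan-3-yl)methanol (racemic), via 3-lithiofuran 17 (not isolated), via lithium alkoxide 18 (not isolated)
Conditions: n-BuLi, THF, −78 °C; then 16, −78 °C; then H2O
Reagents that add atoms: none
Why: Bromine–lithium exchange gives 3-lithiofuran, which keeps its position at −78 °C and should add to the aldehyde (1,2-addition) far faster than it attacks the ring bromide; the carbinol centre is racemic and is removed in step 8.

Step 8
Reactants: 19 (4-bromofuran-2-yl)(furan-3-yl)methanol
Product: 20 4-bromo-2-(furan-3-ylmethyl)furan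
Conditions: Et3SiH, CF3CO2H, CH2Cl2, 0 °C
Reagents that add atoms: none
Why: Ionic hydrogenation: acid ionises the carbinol to a cation stabilised by both furans and Et3SiH delivers hydride to it, a standard deoxygenation of diaryl and heteroaryl carbinols, with excess silane and low temperature keeping the cation from alkylating a second furan.

Step 9
Reactants: 20 4-bromo-2-(furan-3-ylmethyl)furan
Product: 24 [5-(furan-3-ylmethyl)furan-3-yl]methanol, via lithiated furan 21 (not isolated), via lithium hemiaminal alkoxide 22 (not isolated), via aldehyde 23 (not isolated)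
Conditions: n-BuLi, THF, −78 °C; DMF, −78 → 0 °C; then MeOH, NaBH4, 0 °C
Reagents that add atoms: N,N-dimethylformamide, CN(C)C=O
Why: Bromine–lithium exchange at −78 °C should outrun deprotonation of the bridging CH2, formylation of the aryllithium with DMF is standard, and NaBH4 reduces the liberated aldehyde to the primary alcohol in the same flask.

Step 10
Reactants: 24 [5-(furan-3-ylmethyl)furan-3-yl]methanol
Product: 26 4-(chloromethyl)-2-(furan-3-ylmethyl)furan, via mesylate 25 (not isolated)
Conditions: MsCl, 2,4,6-collidine, LiCl, DMF, 0 °C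
Reagents that add atoms: lithium chloride, [Li+].[Cl-]
Why: Mesylation with in situ SN2 displacement by chloride under buffered, non-oxidising conditions is the usual way to make sensitive furylmethyl and allylic chlorides without exposing the rings to acid.

Step 11
Reactants: 14 {[(3R,6Z)-9-bromo-3,7-dimethylnon-6-en-1-yl]oxy}(tert-butyl)dimethylsilane; 26 4-(chloromethyl)-2-(furan-3-ylmethyl)furan
Product: 28 tert-butyl({(3R,6Z)-10-[5-(furan-3-ylmethyl)furan-3-yl]-3,7-dimethyldec-6-en-1-yl}oxy)dimethylsilane, via Grignard reagent 27 (not isolated)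
Conditions: Mg, THF, rt; then 26, Li2CuCl4 (cat.), THF, −20 → 0 °C
Reagents that add atoms: none
Why: Copper-catalysed cross-coupling of a primary alkyl Grignard reagent with a benzylic-type chloride (Li2CuCl4 catalysis) should form C9–C10 by substitution at C10, the homoallylic Grignard reagent holding its Z geometry at these temperatures and the silyl ether being inert.

Step 12
Reactants: 28 tert-butyl({(3R,6Z)-10-[5-(furan-3-ylmethyl)furan-3-yl]-3,7-dimethyldec-6-en-1-yl}oxy)dimethylsilane
Product: 29 (3R,6Z)-10-[5-(furan-3-ylmethyl)furan-3-yl]-3,7-dimethyldec-6-en-1-ol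
Conditions: Bu4NF, THF, 0 °C → rt
Reagents that add atoms: none
Why: Fluoride-induced desilylation is driven by the strong Si–F bond and should free the C1 alcohol without affecting the furans or the alkene.

Step 13
Reactants: 29 (3R,6Z)-10-[5-(furan-3-ylmethyl)furan-3-yl]-3,7-dimethyldec-6-en-1-ol
Product: 30 (3R,6Z)-10-[5-(furan-3-ylmethyl)furan-3-yl]-3,7-dimethyldec-6-enal
Conditions: Dess–Martin periodinane, pyridine, CH2Cl2, 0 °C → rt
Reagents that add atoms: none
Why: Dess–Martin oxidation under pyridine buffering should stop at the aldehyde and is mild enough for electron-rich furans and the trisubstituted alkene; C3 is β to the carbonyl group and cannot epimerise by enolisation.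

Step 14
Reactants: 30 (3R,6Z)-10-[5-(furan-3-ylmethyl)furan-3-yl]-3,7-dimethyldec-6-enal
Product: 31 (3R,6Z)-10-[5-(furan-3-ylmethyl)furan-3-yl]-3,7-dimethyldec-6-enoic acid
Conditions: Ag2O, NaOH, EtOH/H2O, rt; then 1 M HCl to pH 4, 0 °C
Reagents that add atoms: disilver oxide, [Ag+].[Ag+].[O-2]
Why: Oxidation of an aldehyde to the carboxylic acid with Ag2O in aqueous base (Tollens-type oxidation) is selective for the formyl group and should spare both furans and the alkene, which more electrophilic oxidants would endanger.

Step 15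
Reactants: 31 (3R,6Z)-10-[5-(furan-3-ylmethyl)furan-3-yl]-3,7-dimethyldec-6-enoic acid
Product: 32 methyl (3R,6Z)-10-[5-(furan-3-ylmethyl)furan-3-yl]-3,7-dimethyldec-6-enoate
Conditions: MeI, K2CO3, DMF, rt
Reagents that add atoms: iodomethane, CI
Why: SN2 O-methylation of the potassium carboxylate with iodomethane should give the methyl ester under mild base that does not affect the furans, the alkene or the C3 centre.

Compound list

1 | (R)-citronellol, (3R)-3,7-dimethyloct-6-en-1-ol | C[C@H](CCC=C(C)C)CCO | starting material
2 | tert-butyl{[(3R)-3,7-dimethyloct-6-en-1-yl]oxy}dimethylsilane | CC(C)(C)[Si](C)(C)OCC[C@H](C)CCC=C(C)C | intermediate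
3 | 3-{(3R)-5-[(tert-butyldimethylsilyl)oxy]-3-methylpentyl}-5,5-dimethyl-1,2,4-trioxolane (secondary ozonide, ring carbon unassigned, formed in the flask) | CC(C)(C)[Si](C)(C)OCC[C@H](C)CCC1OOC(C)(C)O1 | intermediate
4 | (4R)-6-[(tert-butyldimethylsilyl)oxy]-4-methylhexanal | CC(C)(C)[Si](C)(C)OCC[C@H](C)CCC=O | intermediate
5 | isopropenylmagnesium bromide | C=C(C)[Mg]Br | starting material
6 | bromomagnesium (6R)-8-[(tert-butyldimethylsilyl)oxy]-2,6-dimethyloct-1-en-3-olate (both C3 epimers, formed in the flask) | CC(C)(C)[Si](C)(C)OCC[C@H](C)CCC(O[Mg]Br)C(C)=C | intermediate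
7 | (6R)-8-[(tert-butyldimethylsilyl)oxy]-2,6-dimethyloct-1-en-3-ol (both C3 epimers) | CC(C)(C)[Si](C)(C)OCC[C@H](C)CCC(O)C(C)=C | intermediate
8 | (iodomethyl)tributylstannane | CCCC[Sn](CCCC)(CCCC)CI | starting material
9 | potassium (6R)-8-[(tert-butyldimethylsilyl)oxy]-2,6-dimethyloct-1-en-3-olate (both C3 epimers, formed in the flask) | CC(C)(C)[Si](C)(C)OCC[C@H](C)CCC(O[K])C(C)=C | intermediate
10 | tert-butyl(dimethyl)({(3R)-3,7-dimethyl-6-[(tributylstannyl)methoxy]oct-7-en-1-yl}oxy)silane (both C6 epimers) | CC(C)(C)[Si](C)(C)OCC[C@H](C)CCC(OC[Sn](CCCC)(CCCC)CCCC)C(C)=C | intermediate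
11 | ({[(6R)-8-{[tert-butyl(dimethyl)silyl]oxy}-2,6-dimethyloct-1-en-3-yl]oxy}methyl)lithium (both C3 epimers, formed in the flask) | CC(C)(C)[Si](C)(C)OCC[C@H](C)CCC(OC[Li])C(C)=C | intermediate
12 | lithium (3Z,7R)-9-{[tert-butyl(dimethyl)silyl]oxy}-3,7-dimethylnon-3-en-1-olate (formed in the flask) | CC(C)(C)[Si](C)(C)OCC[C@H](C)CC/C=C(/C)CCO[Li] | intermediate
13 | (3Z,7R)-9-{[tert-butyl(dimethyl)silyl]oxy}-3,7-dimethylnon-3-en-1-ol | CC(C)(C)[Si](C)(C)OCC[C@H](C)CC/C=C(/C)CCO | intermediate
14 | {[(3R,6Z)-9-bromo-3,7-dimethylnon-6-en-1-yl]oxy}(tert-butyl)dimethylsilane | CC(C)(C)[Si](C)(C)OCC[C@H](C)CC/C=C(/C)CCBr | intermediate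
15 | 3-bromofuran | Brc1ccoc1 | starting material
16 | 4-bromofuran-2-carbaldehyde | O=Cc1cc(Br)co1 | starting material
17 | 3-lithiofuran (formed in the flask) | [Li]c1ccoc1 | intermediate
18 | lithium (4-bromofuran-2-yl)(furan-3-yl)methanolate (racemic, formed in the flask) | [Li]OC(c1ccoc1)c1cc(Br)co1 | intermediate
19 | (4-bromofuran-2-yl)(furan-3-yl)methanol (racemic) | OC(c1ccoc1)c1cc(Br)co1 | intermediate
20 | 4-bromo-2-(furan-3-ylmethyl)furan | Brc1coc(Cc2ccoc2)c1 | intermediate
21 | [5-(furan-3-ylmethyl)furan-3-yl]lithium (formed in the flask) | [Li]c1coc(Cc2ccoc2)c1 | intermediate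
22 | lithium (dimethylamino)[5-(furan-3-ylmethyl)furan-3-yl]methanolate (formed in the flask) | CN(C)C(O[Li])c1coc(Cc2ccoc2)c1 | intermediate
23 | 5-(furan-3-ylmethyl)furan-3-carbaldehyde (formed in the flask) | O=Cc1coc(Cc2ccoc2)c1 | intermediate
24 | [5-(furan-3-ylmethyl)furan-3-yl]methanol | OCc1coc(Cc2ccoc2)c1 | intermediate
25 | [5-(furan-3-ylmethyl)furan-3-yl]methyl methanesulfonate (formed in the flask) | CS(=O)(=O)OCc1coc(Cc2ccoc2)c1 | intermediate
26 | 4-(chloromethyl)-2-(furan-3-ylmethyl)furan | ClCc1coc(Cc2ccoc2)c1 | intermediate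
27 | {(3Z,7R)-9-[(tert-butyldimethylsilyl)oxy]-3,7-dimethylnon-3-en-1-yl}magnesium bromide (formed in the flask) | CC(C)(C)[Si](C)(C)OCC[C@H](C)CC/C=C(/C)CC[Mg]Br | intermediate
28 | tert-butyl({(3R,6Z)-10-[5-(furan-3-ylmethyl)furan-3-yl]-3,7-dimethyldec-6-en-1-yl}oxy)dimethylsilane | CC(C)(C)[Si](C)(C)OCC[C@H](C)CC/C=C(/C)CCCc1coc(Cc2ccoc2)c1 | intermediate
29 | (3R,6Z)-10-[5-(furan-3-ylmethyl)furan-3-yl]-3,7-dimethyldec-6-en-1-ol | OCC[C@H](C)CC/C=C(/C)CCCc1coc(Cc2ccoc2)c1 | intermediate
30 | (3R,6Z)-10-[5-(furan-3-ylmethyl)furan-3-yl]-3,7-dimethyldec-6-enal | O=CC[C@H](C)CC/C=C(/C)CCCc1coc(Cc2ccoc2)c1 | intermediate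
31 | (3R,6Z)-10-[5-(furan-3-ylmethyl)furan-3-yl]-3,7-dimethyldec-6-enoic acid | OC(=O)C[C@H](C)CC/C=C(/C)CCCc1coc(Cc2ccoc2)c1 | intermediate
32 | methyl (3R,6Z)-10-[5-(furan-3-ylmethyl)furan-3-yl]-3,7-dimethyldec-6-enoate | COC(=O)C[C@H](C)CC/C=C(/C)CCCc1coc(Cc2ccoc2)c1 | target

Total step count: 15 (chain: steps 1–6; bis-furan fragment: steps 7–10; coupling and end game: steps 11–15).
Longest linear sequence: 11 steps (steps 1–6, then 11–15).

Steps most likely to fail

1. Step 5. What may go wrong: loss of Z selectivity if the rearrangement passes through a later transition state, or diversion of the carbanion into a [1,2] shift or into simple protonation. The fallback sets out from aldehyde 4 and builds the same alkene by olefination. A Still–Gennari olefination with ethyl 2-[bis(2,2,2-trifluoroethoxy)phosphoryl]propanoate (KN(SiMe3)2, 18-crown-6, THF, −78 °C) should give the Z enoate F1, in which C5 and the ester carbon (the future C8) are already cis. Reduction with i-Bu2AlH (CH2Cl2, −78 °C) should give the Z allylic alcohol F2, and an Appel reaction (CBr4, PPh3, CH2Cl2, −20 °C) the Z allylic bromide F3. Copper-catalysed substitution (CuI cat., THF, 0 °C) with (isopropoxydimethylsilyl)methylmagnesium chloride would add C9 as the homoallylic silane F4. Tamao oxidation (H2O2, KF, KHCO3, THF/MeOH, rt) would then turn the C–Si bond into the C9 alcohol, and the fallback comes back to the route at 13.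

2. Step 8. What may go wrong: the furyl-stabilised cation alkylates a second furan ring faster than it accepts hydride, so that oligomers form, or the acid opens the rings. The fallback sets out from carbinol 19 and avoids cations altogether. Oxidation with MnO2 (CH2Cl2, rt) should give the diaryl ketone F5. A Wolff–Kishner reduction (N2H4·H2O, KOH, diethylene glycol, 130 → 190 °C) would pass through the hydrazone F6 and lose nitrogen to leave the methylene bridge, and the fallback comes back to the route at 20.

3. Step 11. What may go wrong: incomplete formation of the Grignard reagent, Wurtz-type homocoupling of either halide, or attack on ring A instead of substitution at C10. The fallback sets out from chloride 26 and bromide 14 and makes C9–C10 by sulfone alkylation. Displacement of chloride with PhSO2Na (DMF, rt) should give the furylmethyl phenyl sulfone F7. Deprotonation with n-BuLi (THF, −78 °C) would give the lithiated sulfone F8, since the CH2 next to sulfur is far more acidic than the CH2 between the rings. Alkylation with 14 (THF/DMPU, −78 °C → rt) should give the C10 sulfone F9 as a mixture of C10 epimers. Reductive desulfonylation with sodium amalgam (Na/Hg, Na2HPO4, MeOH, −20 °C) would remove the sulfonyl group, and the fallback comes back to the route at 28.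

Further compounds

F1 | step 5 | ethyl (2Z,6R)-8-{[tert-butyl(dimethyl)silyl]oxy}-2,6-dimethyloct-2-enoate | CC(C)(C)[Si](C)(C)OCC[C@H](C)CC/C=C(/C)C(=O)OCC
F2 | step 5 | (2Z,6R)-8-{[tert-butyl(dimethyl)silyl]oxy}-2,6-dimethyloct-2-en-1-ol | CC(C)(C)[Si](C)(C)OCC[C@H](C)CC/C=C(/C)CO
F3 | step 5 | {[(3R,6Z)-8-bromo-3,7-dimethyloct-6-en-1-yl]oxy}(tert-butyl)dimethylsilane | CC(C)(C)[Si](C)(C)OCC[C@H](C)CC/C=C(/C)CBr
F4 | step 5 | tert-butyl({(3R,6Z)-9-[dimethyl(propan-2-yloxy)silyl]-3,7-dimethylnon-6-en-1-yl}oxy)dimethylsilane | CC(C)(C)[Si](C)(C)OCC[C@H](C)CC/C=C(/C)CC[Si](C)(C)OC(C)C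
F5 | step 8 | (4-bromofuran-2-yl)(furan-3-yl)methanone | O=C(c1ccoc1)c1cc(Br)co1
F6 | step 8 | (4-bromofuran-2-yl)(furan-3-yl)methanone hydrazone | NN=C(c1ccoc1)c1cc(Br)co1
F7 | step 11 | 2-(furan-3-ylmethyl)-4-[(phenylsulfonyl)methyl]furan | O=S(=O)(Cc1coc(Cc2ccoc2)c1)c1ccccc1
F8 | step 11 | {[5-(furan-3-ylmethyl)furan-3-yl](phenylsulfonyl)methyl}lithium | [Li]C(c1coc(Cc2ccoc2)c1)S(=O)(=O)c1ccccc1
F9 | step 11 | tert-butyl({(3R,6Z)-10-[5-(furan-3-ylmethyl)furan-3-yl]-3,7-dimethyl-10-(phenylsulfonyl)dec-6-en-1-yl}oxy)dimethylsilane (both C10 epimers) | CC(C)(C)[Si](C)(C)OCC[C@H](C)CC/C=C(/C)CCC(c1coc(Cc2ccoc2)c1)S(=O)(=O)c1ccccc1
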